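**Assumption:** germacranolide numbering is used for atom labels (ring C1–C10, lactone C8–O/C11(=C13)/C12=O, C14 on C10, C15 on C4). The target is then (4R,7S,8S,9R,10S) with a (2′R)-2-methylbutanoate, exactly as in the given SMILES.

## Retrosynthetic overview

1. Target ⇐ C5 carbinol **16**. The ten-membered carbocycle is closed last, at C6–C7, by a radical allyl-transfer (SH2′) macrocyclisation: a C6 primary radical adds to C7 of a 3-(tosylmethyl)butenolide, which sets C7 and releases the exocyclic methylene in the same event.
2. The radical acceptor comes from an α-methylene-γ-butyrolactone (this lactone ring is made first) by iodosulfonylation/dehydroiodination; the radical precursor (iodohydrin) comes from the C5=C6 vinyl group.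
3. The lactone comes from a chelation-controlled In Barbier allylation/lactonisation of a 2,3-dihydroxy aldehyde (sets C8); the C9 ester is installed by selective acylation.
4. C9/C10 come from Sharpless epoxidation of an (E)-allylic alcohol plus Payne rearrangement–opening; the allylic alcohol comes from alkyne carboalumination.
5. C4 comes from a Cu-catalysed asymmetric allylic methylation of (E)-1,6-dibromohex-2-ene.

## Route

**Step 1**
Reactants: **1** 5-bromopent-1-ene; **2** (E)-1,4-dibromobut-2-ene
Product: **3** (E)-1,6-dibromohex-2-ene
Conditions: Grubbs II (2 mol %), **2** (3 equiv), CH2Cl2, 40 °C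
Reagents that add atoms: none
Why: Olefin cross-metathesis of a terminal alkene with a symmetrical allylic dibromide gives the E-allylic bromide (E:Z about 9:1); no stereocentre is formed.

**Step 2**
Reactants: **3**
Product: **4** (R)-6-bromo-3-methylhex-1-ene
Conditions: MeMgBr (1.2 equiv), CuBr·SMe2 (1 mol %), Taniaphos (1.2 mol %; ligand antipode chosen to give R), CH2Cl2, −78 °C
Reagents that add atoms: methylmagnesium bromide, C[Mg]Br
Why: Cu-catalysed asymmetric allylic alkylation (SN2′, branched-selective) sets C4; the primary alkyl bromide does not react at −78 °C.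

**Step 3**
Reactants: **4**
Product: **5** (R)-3-methyloct-1-en-7-yne
Conditions: LiC≡CH·ethylenediamine, DMSO, 10 °C → rt
Reagents that add atoms: lithium acetylide (ethylenediamine complex), [Li]C#C
Why: SN2 alkylation of acetylide at the primary bromide; C4 is untouched.

**Step 4**
Reactants: **5**
Product: **6** (2E,7R)-3,7-dimethylnona-2,8-dien-1-ol
Conditions: AlMe3 (2.5 equiv), Cp2ZrCl2 (25 mol %), CH2Cl2, 0 °C → rt; then n-BuLi, (CH2O)n, THF, −78 °C → rt
Reagents that add atoms: trimethylaluminium, C[Al](C)C; paraformaldehyde, C=O
Why: Negishi Zr-catalysed syn-carboalumination of the terminal alkyne (Me to the internal carbon), then hydroxymethylation of the alkenylaluminate, gives the E-trisubstituted allylic alcohol; the isolated vinyl group is unreactive.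

**Step 5**
Reactants: **6**
Product: **7** [(2S,3S)-3-methyl-3-[(4R)-4-methylhex-5-en-1-yl]oxiran-2-yl]methanol
Conditions: Ti(OiPr)4 (10 mol %), L-(+)-DET (12 mol %), t-BuOOH, 4 Å MS, CH2Cl2, −20 °C
Reagents that add atoms: tert-butyl hydroperoxide, CC(C)(C)OO
Why: Sharpless asymmetric epoxidation reacts only at the allylic-alcohol alkene; L-(+)-tartrate gives the (2S,3S) epoxide, as for geraniol, which fixes C10.

**Step 6**
Reactants: **7**
Product: **8** (2R,3S,7R)-3,7-dimethylnon-8-ene-1,2,3-triol
Conditions: 0.5 M NaOH, t-BuOH/H2O, 70 °C
Reagents that add atoms: sodium hydroxide/water, [OH-].[Na+]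
Why: Payne rearrangement followed by hydroxide attack at C1 of the terminal epoxide gives net inversion at the secondary carbon (C9 → R) and retention at the tertiary carbinol (C10 = S).

**Step 7**
Reactants: **8**
Product: **9** (2S,3S,7R)-2,3-dihydroxy-3,7-dimethylnon-8-enal (used crude)
Conditions: TEMPO (10 mol %), PhI(OAc)2 (1.1 equiv), CH2Cl2, rt
Reagents that add atoms: none
Why: Oxoammonium (TEMPO) oxidation is selective for the primary alcohol over the secondary and tertiary ones; neutral conditions leave the α-stereocentre intact.

**Step 8**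
Reactants: **9**; **10** methyl 2-(bromomethyl)acrylate
Product: **11** (5S)-5-[(1R,2S,6R)-1,2-dihydroxy-2,6-dimethyloct-7-en-1-yl]-3-methylideneoxolan-2-one
Conditions: In powder (1.5 equiv), **10** (1.5 equiv), THF/H2O 1:1, rt; then 1 M HCl
Reagents that add atoms: none besides reactant **10**
Why: Indium Barbier allylation in water under chelation by the free α-hydroxyl gives the 8,9-syn adduct (C8 = S), and the γ-hydroxy ester lactonises to the α-methylene-γ-butyrolactone.

**Step 9**
Reactants: **11**; **12** (R)-2-methylbutanoic acid
Product: **13** (1R,2S,6R)-2-hydroxy-2,6-dimethyl-1-[(2S)-4-methylidene-5-oxooxolan-2-yl]oct-7-en-1-yl (2R)-2-methylbutanoate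
Conditions: **12**, 2,4,6-trichlorobenzoyl chloride, Et3N; then DMAP, toluene, rt
Reagents that add atoms: none besides reactant **12**
Why: Yamaguchi esterification acylates the secondary C9–OH while the tertiary C10–OH stays free; the acid's α-stereocentre is retained.

**Step 10**
Reactants: **13**
Product: **14** (1R,2S,6R,7RS)-2,7-dihydroxy-8-iodo-2,6-dimethyl-1-[(2S)-4-methylidene-5-oxooxolan-2-yl]octyl (2R)-2-methylbutanoate
Conditions: NIS (1.3 equiv), MeCN/H2O 4:1, 0 °C → rt, dark
Reagents that add atoms: N-iodosuccinimide, O=C1CCC(=O)N1I; water, O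
Why: Markovnikov iodohydroxylation of the only electron-rich alkene (the α-methylene lactone is inert to I+); the C5 epimer mixture is irrelevant because C5 is oxidised in step 13.

**Step 11**
Reactants: **14**
Product: **15** (1R,2S,6R,7RS)-2,7-dihydroxy-8-iodo-2,6-dimethyl-1-[(2S)-4-(tosylmethyl)-5-oxo-2,5-dihydrofuran-2-yl]octyl (2R)-2-methylbutanoate
Conditions: TsNa, I2, EtOAc/H2O, visible light, rt; then Et3N, CH2Cl2, 0 °C → rt
Reagents that add atoms: sodium p-toluenesulfinate, Cc1ccc(cc1)S(=O)[O-].[Na+]
Why: Radical iodosulfonylation of the acrylate-type exocyclic alkene, then dehydroiodination/isomerisation, gives the conjugated endocyclic allyl sulfone (by analogy with methacrylate → 2-(tosylmethyl)acrylate); the alkyl iodide and C8 are not affected by sulfonyl radicals or mild amine base.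

**Step 12 (key step)**
Reactants: **15**
Product: **16** (4R,5RS,7S,8S,9R,10S)-5,10-dihydroxy-9-[(2R)-2-methylbutanoyloxy]germacr-11(13)-en-8,12-olide (5-deoxo-5-hydroxy target)
Conditions: (Bu3Sn)2 (1 equiv), hν (sunlamp), PhH, 80 °C, **15** added by syringe pump to 1 mM
Reagents that add atoms: none
Why: Proposed new method: Bu3Sn• abstracts iodine to give a nucleophilic primary β-hydroxyalkyl radical at C6, which adds 10-exo to the electrophilic β-carbon (C7) of the butenolide; the resulting α-carbonyl radical β-fragments irreversibly, expelling Ts• (which regenerates Bu3Sn• from the ditin) and creating the C11=C13 methylene. No H-donor is present, so the radical has the long effective lifetime of atom-transfer conditions. Closest known reactions are intermolecular radical allylation with 2-(sulfonylmethyl)acrylates (allyl sulfone SH2′) and Porter/Pattenden-type radical macrocyclisations onto enoates. C7 (S) is set by C–C bond formation anti to the C8–C9 bond, as in radical additions to γ-substituted butenolides, giving the trans-fused lactone; this selectivity is expected, not guaranteed.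

**Step 13**
Reactants: **16**
Product: **17** ineupatorolide A
Conditions: Dess–Martin periodinane, NaHCO3, CH2Cl2, 0 °C → rt
Reagents that add atoms: none
Why: Dess–Martin oxidation of the only secondary alcohol (both C5 epimers converge); buffered, non-basic conditions do not epimerise C4 or touch the tertiary alcohol and α-methylene lactone.

## Compound list

1 | 5-bromopent-1-ene | C=CCCCBr | starting material
2 | (E)-1,4-dibromobut-2-ene | BrC/C=C/CBr | starting material
3 | (E)-1,6-dibromohex-2-ene | BrC/C=C/CCCBr | intermediate
4 | (R)-6-bromo-3-methylhex-1-ene | C=C[C@H](C)CCCBr | intermediate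
5 | (R)-3-methyloct-1-en-7-yne | C=C[C@H](C)CCCC#C | intermediate
6 | (2E,7R)-3,7-dimethylnona-2,8-dien-1-ol | OC/C=C(\C)CCC[C@@H](C)C=C | intermediate
7 | [(2S,3S)-3-methyl-3-[(4R)-4-methylhex-5-en-1-yl]oxiran-2-yl]methanol | OC[C@@H]1O[C@@]1(C)CCC[C@@H](C)C=C | intermediate
8 | (2R,3S,7R)-3,7-dimethylnon-8-ene-1,2,3-triol | OC[C@@H](O)[C@@](C)(O)CCC[C@@H](C)C=C | intermediate
9 | (2S,3S,7R)-2,3-dihydroxy-3,7-dimethylnon-8-enal | O=C[C@@H](O)[C@@](C)(O)CCC[C@@H](C)C=C | intermediate
10 | methyl 2-(bromomethyl)acrylate | C=C(CBr)C(=O)OC | starting material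
11 | (5S)-5-[(1R,2S,6R)-1,2-dihydroxy-2,6-dimethyloct-7-en-1-yl]-3-methylideneoxolan-2-one | C=C1C(=O)O[C@@H](C1)[C@@H](O)[C@@](C)(O)CCC[C@@H](C)C=C | intermediate
12 | (R)-2-methylbutanoic acid | CC[C@@H](C)C(=O)O | starting material
13 | C9 (2R)-2-methylbutanoate of 11 | C=C1C(=O)O[C@@H](C1)[C@@H](OC(=O)[C@H](C)CC)[C@@](C)(O)CCC[C@@H](C)C=C | intermediate
14 | C5/C6 iodohydrin of 13 (C5 epimers) | C=C1C(=O)O[C@@H](C1)[C@@H](OC(=O)[C@H](C)CC)[C@@](C)(O)CCC[C@@H](C)C(O)CI | intermediate
15 | 3-(tosylmethyl)butenolide iodohydrin (C5 epimers) | O=C1O[C@@H](C=C1CS(=O)(=O)c1ccc(C)cc1)[C@@H](OC(=O)[C@H](C)CC)[C@@](C)(O)CCC[C@@H](C)C(O)CI | intermediate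
16 | 5-deoxo-5-hydroxy-ineupatorolide A (C5 epimers) | C=C1C(=O)O[C@@H]2[C@@H](OC(=O)[C@H](C)CC)[C@@](C)(O)CCC[C@@H](C)C(O)C[C@@H]12 | intermediate
17 | ineupatorolide A | C=C1C(=O)O[C@@H]2[C@@H](OC(=O)[C@H](C)CC)[C@@](C)(O)CCC[C@@H](C)C(=O)C[C@@H]12 | target

## Summary

**Total steps:** 13. **Longest linear sequence:** 13 (fully linear from **1**/**2**; **10** and **12** are purchased).

**Steps most likely to fail, with fallbacks:**

1. **Step 12 (10-exo radical allyl-transfer macrocyclisation).** The ring closure is slow for a medium ring and can lose to 1,5-H transfer or oligomerisation, or give the cis-fused lactone. Fallback: close the ring at C7–C8 instead, by SmI2 ketyl–olefin cyclisation of an acyclic C8 aldehyde onto a C6–C7 2-(acetoxymethyl)enoate (ketyl addition, β-elimination of acetate, lactonisation), with C5 carried as a protected alcohol.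

2. **Step 11 (iodosulfonylation/dehydroiodination in the presence of the iodohydrin).** The elimination may give the exocyclic vinyl sulfone, and base may close the iodohydrin to the epoxide or erode C8. Fallback: deliberately convert **14** to the terminal epoxide (latent iodohydrin), carry out the sulfone transposition on that, and reopen with MgI2 just before the radical step.

3. **Steps 7–8 (sensitive dihydroxy aldehyde; chelation-controlled In allylation).** The aldehyde may over-oxidise or dimerise, and the 8,9-syn:anti ratio may be modest. Fallback: catalyst-controlled Ir-catalysed transfer-hydrogenative 2-(alkoxycarbonyl)allylation directly from the primary alcohol of **8**, which avoids the free aldehyde and sets C8 by the chiral catalyst.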